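**Strategy.** The target (numbered as a 6-oxabicyclo[3.2.2]non-3-ene) is treated as the Baeyer–Villiger product of a bicyclo[3.2.1]oct-3-ene-2,8-dione. Its lactone bridge O6–C7 is an oxygen-expanded ketone bridge. Its enone bridge C2(=O)–C3(allyl)=C4H spans C1 and C5, which sit cis across the lactone ring, a cyclopentanone before oxygen insertion. The route rests on making the C3=C4 double bond by ring-closing metathesis between a vinyl group on C5 and a 2-methylenepent-4-enoyl group on C1. One operation closes the six-membered enone ring, creates the bridged bicycle and leaves the allyl group in place. The precursor is a 2-methoxy-2-vinyl-3-methyl-4-aryl-5-acylcyclopentanone, assembled by substrate-controlled relay from one purchased silyloxy stereocentre.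

Key step: step 9

Remark: 1 and the THF solution of 2 are taken as purchased; β-diketone 19 is drawn in its keto form although it should be largely enolised.

Step 1
Reactants: 1 (S)-4-(tert-butyldimethylsilyloxy)cyclopent-2-en-1-one; 2 (3,4,5-trimethoxyphenyl)magnesium bromide
Product: 3 (3R,4S)-4-(tert-butyldimethylsilyloxy)-3-(3,4,5-trimethoxyphenyl)cyclopentan-1-one (trans)
Conditions: 2 (1.5 equiv), CuBr·SMe2 (10 mol%), THF, −78 to −40 °C; sat. aq NH4Cl
Reagents that add atoms: (3,4,5-trimethoxyphenyl)magnesium bromide 2, COc1cc([Mg]Br)cc(OC)c1OC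
Why: Copper-catalysed 1,4-addition of the aryl Grignard reagent (organocuprate conjugate addition); the aryl group enters C3 on the face opposite the C4 silyloxy group, so the purchased stereocentre sets the benzylic one.

Step 2
Reactants: 3 (3R,4S)-4-(tert-butyldimethylsilyloxy)-3-(3,4,5-trimethoxyphenyl)cyclopentan-1-one
Product: 4 (S)-4-(3,4,5-trimethoxyphenyl)cyclopent-2-en-1-one
Conditions: DBU (1.05 equiv), CH2Cl2, −20 to 0 °C, short contact; AcOH quench
Reagents that add atoms: none
Why: E1cB elimination of the β-silyloxy group through the C5 enolate gives the conjugated enone and removes the purchased stereocentre after it has done its work; low temperature and one equivalent of base are meant to spare the γ-benzylic stereocentre.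

Step 3
Reactants: 4 (S)-4-(3,4,5-trimethoxyphenyl)cyclopent-2-en-1-one; 5 iodine
Product: 6 (S)-2-iodo-4-(3,4,5-trimethoxyphenyl)cyclopent-2-en-1-one
Conditions: I2 (1.5 equiv), pyridine/CH2Cl2, 0 °C to rt
Reagents that add atoms: iodine 5, II
Why: α-Iodination of the enone by pyridine addition, iodination and elimination (Baylis–Hillman-type α-halogenation of cycloalkenones); no stereocentre is touched.

Step 4
Reactants: 6 (S)-2-iodo-4-(3,4,5-trimethoxyphenyl)cyclopent-2-en-1-one; 7 tributyl(vinyl)stannane
Product: 8 (S)-4-(3,4,5-trimethoxyphenyl)-2-vinylcyclopent-2-en-1-one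
Conditions: 7 (1.2 equiv), Pd2(dba)3 (2.5 mol%), AsPh3 (10 mol%), CuI (10 mol%), NMP, rt; used at once
Reagents that add atoms: tributyl(vinyl)stannane 7, C=C[Sn](CCCC)(CCCC)CCCC
Why: Stille cross-coupling of the α-iodoenone with the vinylstannane under neutral conditions that leave the γ-stereocentre alone.

Step 5
Reactants: 8 (S)-4-(3,4,5-trimethoxyphenyl)-2-vinylcyclopent-2-en-1-one; 9 methyllithium; 10 2-(phenylsulfonyl)-3-phenyloxaziridine
Product: 12 (2S,3R,4S)-2-hydroxy-3-methyl-4-(3,4,5-trimethoxyphenyl)-2-vinylcyclopentan-1-one, via lithium dienolate 11 (not isolated)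
Conditions: CuI (1.1 equiv), 9 (2.2 equiv), Et2O, 0 °C (gives Me2CuLi); 8, THF/Et2O, −78 °C; then 10 (2.5 equiv), −78 to −40 °C; aq NH4Cl
Reagents that add atoms: methyllithium 9 (delivered as Me2CuLi), [Li]C; 2-(phenylsulfonyl)-3-phenyloxaziridine 10, O=S(=O)(N1OC1c1ccccc1)c1ccccc1
Why: Tandem organocuprate 1,4-addition and enolate hydroxylation with an N-sulfonyloxaziridine (Davis oxidation): methyl adds to C3 anti to the C4 aryl group, and the oxidant attacks the α-carbon of dienolate 11 anti to the new methyl group, which places hydroxyl trans and vinyl cis to methyl, the same sense as electrophile trapping in three-component couplings of cyclopentenones.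

Step 6
Reactants: 12 (2S,3R,4S)-2-hydroxy-3-methyl-4-(3,4,5-trimethoxyphenyl)-2-vinylcyclopentan-1-one; 13 methyl trifluoromethanesulfonate
Product: 14 (2S,3R,4S)-2-methoxy-3-methyl-4-(3,4,5-trimethoxyphenyl)-2-vinylcyclopentan-1-one
Conditions: 13 (3 equiv), 2,6-di-tert-butyl-4-methylpyridine (4 equiv), CH2Cl2, rt to 40 °C
Reagents that add atoms: methyl trifluoromethanesulfonate 13, COS(=O)(=O)C(F)(F)F
Why: O-Methylation of the hindered tertiary alcohol with methyl triflate and a non-nucleophilic pyridine base, which avoids enolate C-methylation and α-ketol rearrangement; no stereocentre changes.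

Step 7 (side branch)
Reactants: 15 allylmalonic acid; 16 formaldehyde (as paraformaldehyde)
Product: 17 2-methylenepent-4-enoic acid
Conditions: (CH2O)n (1.5 equiv), Et2NH (1.5 equiv), EtOAc, reflux
Reagents that add atoms: formaldehyde 16, C=O
Why: Mannich-type condensation of the substituted malonic acid with formaldehyde followed by decarboxylative elimination (Knoevenagel–Doebner-type methylenation) gives the 2-substituted acrylic acid.

Step 8
Reactants: 14 (2S,3R,4S)-2-methoxy-3-methyl-4-(3,4,5-trimethoxyphenyl)-2-vinylcyclopentan-1-one; 17 2-methylenepent-4-enoic acid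
Product: 19 (2S,3R,4R,5R)-2-methoxy-3-methyl-5-(2-methylenepent-4-enoyl)-4-(3,4,5-trimethoxyphenyl)-2-vinylcyclopentan-1-one, via 2-methylenepent-4-enoyl chloride 18 (not isolated)
Conditions: 17, (COCl)2, DMF (cat.), CH2Cl2, 0 °C to rt, evaporate; then 14, MgBr2·OEt2 (2.5 equiv), i-Pr2NEt (3 equiv), CH2Cl2, 0 °C to rt
Reagents that add atoms: 2-methylenepent-4-enoic acid 17 (as its chloride 18), C=CCC(=C)C(=O)O
Why: Crossed Claisen C-acylation by soft enolisation: the magnesium-chelated enolate can form only at C5, the sole α-position bearing hydrogen, and the new epimerisable centre settles trans to the C4 aryl group, hence cis to the C2 vinyl group.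

Step 9
Reactants: 19 (2S,3R,4R,5R)-2-methoxy-3-methyl-5-(2-methylenepent-4-enoyl)-4-(3,4,5-trimethoxyphenyl)-2-vinylcyclopentan-1-one
Product: 20 (1R,5R,6R,7R)-3-allyl-5-methoxy-6-methyl-7-(3,4,5-trimethoxyphenyl)bicyclo[3.2.1]oct-3-ene-2,8-dione
Conditions: second-generation Hoveyda–Grubbs catalyst RuCl2(H2IMes)(=CH-C6H4-2-OiPr) (10 mol%, two portions), 1,4-benzoquinone (20 mol%), toluene (0.002 M), 80 °C, argon sparge
Reagents that add atoms: none
Why: Ruthenium-carbene olefin metathesis ([2+2] cycloaddition and cycloreversion through ruthenacyclobutanes, with loss of ethylene) joins the vinyl carbon on C5 to the methylene carbon of the 2-methylene ketone; the closest known reaction types are ring-closing metathesis of 1,1-disubstituted α-methylene ketones to 2-substituted cycloalkenones and of cis-1,3-dialkenyl cyclopentanes to bridged bicyclo[3.2.1]octenes. The six-membered ring (C1, C2, C3, C4, C5, C8 of the bicyclooctene) is closed across the 1,3-positions of the cyclopentanone, with the new double bond endocyclic and the allyl group left on C3. No stereocentre is created, but C1 is fixed: the β-diketone methine epimerises through its enol, and only the epimer with the acyl group cis to the C5 vinyl group (also the thermodynamic one, trans to the C7 aryl group) can cyclise. The step needs site selectivity among three alkenes: only the vinyl/methylene pair gives an unstrained six-membered ring, a carbene on the allyl terminus could close only an eight-membered bridged ring or revert with ethylene, and the trisubstituted enone of the product is not re-opened, so the mixture should drain into 20. Benzoquinone is added against ruthenium-hydride migration of the skipped diene, and high dilution against cross-metathesis.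

Step 10
Reactants: 20 (1R,5R,6R,7R)-3-allyl-5-methoxy-6-methyl-7-(3,4,5-trimethoxyphenyl)bicyclo[3.2.1]oct-3-ene-2,8-dione; 21 3-chloroperoxybenzoic acid
Product: 22 (1R,5S,8R,9R)-3-allyl-5-methoxy-9-methyl-8-(3,4,5-trimethoxyphenyl)-6-oxabicyclo[3.2.2]non-3-ene-2,7-dione (CNP0298078.1)
Conditions: 21 (1.2 equiv), solid Na2HPO4 buffer, CH2Cl2, 0 °C
Reagents that add atoms: 3-chloroperoxybenzoic acid 21, OOC(=O)c1cccc(Cl)c1
Why: Baeyer–Villiger oxidation: the peracid adds to the strained, doubly activated C8 bridge ketone and the methoxy-bearing bridgehead C5 migrates with retention (oxygen-stabilised and more electron-rich than C1, which is flanked by the second carbonyl), so oxygen is inserted between C8 and C5 to give the bridged methoxy lactone, while the enone carbonyl and the terminal allyl alkene should react more slowly.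

**Compound list**

1 | (S)-4-(tert-butyldimethylsilyloxy)cyclopent-2-en-1-one | O=C1C=C[C@@H](O[Si](C)(C)C(C)(C)C)C1 | starting material
2 | (3,4,5-trimethoxyphenyl)magnesium bromide | COc1cc([Mg]Br)cc(OC)c1OC | starting material
3 | (3R,4S)-4-(tert-butyldimethylsilyloxy)-3-(3,4,5-trimethoxyphenyl)cyclopentan-1-one | O=C1C[C@H](c2cc(OC)c(OC)c(OC)c2)[C@@H](O[Si](C)(C)C(C)(C)C)C1 | intermediate
4 | (S)-4-(3,4,5-trimethoxyphenyl)cyclopent-2-en-1-one | O=C1C=C[C@@H](c2cc(OC)c(OC)c(OC)c2)C1 | intermediate
5 | iodine | II | starting material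
6 | (S)-2-iodo-4-(3,4,5-trimethoxyphenyl)cyclopent-2-en-1-one | O=C1C(I)=C[C@@H](c2cc(OC)c(OC)c(OC)c2)C1 | intermediate
7 | tributyl(vinyl)stannane | C=C[Sn](CCCC)(CCCC)CCCC | starting material
8 | (S)-4-(3,4,5-trimethoxyphenyl)-2-vinylcyclopent-2-en-1-one | C=CC1=C[C@@H](c2cc(OC)c(OC)c(OC)c2)CC1=O | intermediate
9 | methyllithium | [Li]C | starting material
10 | 2-(phenylsulfonyl)-3-phenyloxaziridine | O=S(=O)(N1OC1c1ccccc1)c1ccccc1 | starting material
11 | lithium (3R,4S)-3-methyl-4-(3,4,5-trimethoxyphenyl)-2-vinylcyclopent-1-en-1-olate | C=CC1=C(O[Li])C[C@H](c2cc(OC)c(OC)c(OC)c2)[C@H]1C | intermediate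
12 | (2S,3R,4S)-2-hydroxy-3-methyl-4-(3,4,5-trimethoxyphenyl)-2-vinylcyclopentan-1-one | C=C[C@@]1(O)C(=O)C[C@H](c2cc(OC)c(OC)c(OC)c2)[C@H]1C | intermediate
13 | methyl trifluoromethanesulfonate | COS(=O)(=O)C(F)(F)F | starting material
14 | (2S,3R,4S)-2-methoxy-3-methyl-4-(3,4,5-trimethoxyphenyl)-2-vinylcyclopentan-1-one | C=C[C@@]1(OC)C(=O)C[C@H](c2cc(OC)c(OC)c(OC)c2)[C@H]1C | intermediate
15 | allylmalonic acid | C=CCC(C(=O)O)C(=O)O | starting material
16 | formaldehyde (as paraformaldehyde) | C=O | starting material
17 | 2-methylenepent-4-enoic acid | C=CCC(=C)C(=O)O | intermediate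
18 | 2-methylenepent-4-enoyl chloride | C=CCC(=C)C(=O)Cl | intermediate
19 | (2S,3R,4R,5R)-2-methoxy-3-methyl-5-(2-methylenepent-4-enoyl)-4-(3,4,5-trimethoxyphenyl)-2-vinylcyclopentan-1-one | C=C[C@@]1(OC)C(=O)[C@@H](C(=O)C(=C)CC=C)[C@H](c2cc(OC)c(OC)c(OC)c2)[C@H]1C | intermediate
20 | (1R,5R,6R,7R)-3-allyl-5-methoxy-6-methyl-7-(3,4,5-trimethoxyphenyl)bicyclo[3.2.1]oct-3-ene-2,8-dione | C=CCC1=C[C@@]2(OC)C(=O)[C@@H](C1=O)[C@H](c3cc(OC)c(OC)c(OC)c3)[C@H]2C | intermediate
21 | 3-chloroperoxybenzoic acid | OOC(=O)c1cccc(Cl)c1 | starting material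
22 | (1R,5S,8R,9R)-3-allyl-5-methoxy-9-methyl-8-(3,4,5-trimethoxyphenyl)-6-oxabicyclo[3.2.2]non-3-ene-2,7-dione | C=CCC1=C[C@@]2(OC)OC(=O)[C@@H](C1=O)[C@H](c1cc(OC)c(OC)c(OC)c1)[C@H]2C | target

**Total step count:** 10. **Longest linear sequence:** 9 steps (steps 1–6 and 8–10); step 7 is a one-step side branch.

**Steps most likely to fail**

Step 9. The ruthenium carbene may be held at the unhindered allyl terminus and by the enolised β-diketone, so that closure onto the congested vinyl group stalls. Cross-metathesis, or conjugate closure of the enol oxygen onto the methylene ketone, could then take over. The fallback sets out from 14 and removes both the third alkene and the enolisable diketone. Aldol addition of the lithium enolate of 14 (LDA, THF, −78 °C) to acrolein should give, trans to the aryl group, 5-(1-hydroxyprop-2-enyl)-2-methoxy-3-methyl-4-(3,4,5-trimethoxyphenyl)-2-vinylcyclopentan-1-one F1 as a mixture of carbinol epimers. Ring-closing metathesis of this simple diene (second-generation Grubbs catalyst RuCl2(H2IMes)(PCy3)(=CHPh), CH2Cl2, 40 °C) should give 2-hydroxy-5-methoxy-6-methyl-7-(3,4,5-trimethoxyphenyl)bicyclo[3.2.1]oct-3-en-8-one F2. Dess–Martin oxidation should give 5-methoxy-6-methyl-7-(3,4,5-trimethoxyphenyl)bicyclo[3.2.1]oct-3-ene-2,8-dione F3, which is 20 without its allyl group. Iodine in pyridine should give the 3-iodo enone F4. Stille coupling with allyltributylstannane (Pd2(dba)3, AsPh3, CuI) comes back to the route at 20.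

Step 5. Methylcopper may consume the oxaziridine, the new alkoxide may add to the sulfonimine by-product, and the dienolate may be oxidised with eroded site or facial selectivity. The fallback sets out from 8 and separates the two events. Addition of Me2CuLi in the presence of TMSCl and Et3N should give the isolable trimethylsilyl dienol ether of the conjugate adduct, trimethyl{[(3R,4S)-3-methyl-4-(3,4,5-trimethoxyphenyl)-2-vinylcyclopent-1-en-1-yl]oxy}silane F5. Methyllithium (THF, 0 °C) regenerates the copper-free lithium dienolate 11. This is hydroxylated at −78 °C with (camphorsulfonyl)oxaziridine, whose ketimine by-product does not capture alkoxides. The sequence comes back to the route at 12.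

Step 10. Epoxidation of the allyl alkene may compete with oxygen insertion, and the acylal may open under the acid formed. The fallback sets out from 14 and does the oxidation before the allyl group and the second carbonyl are present. Baeyer–Villiger oxidation of 14 (21, buffer) should give (4S,5R,6R)-6-methoxy-5-methyl-4-(3,4,5-trimethoxyphenyl)-6-vinyltetrahydro-2H-pyran-2-one F6. C-Acylation of its lithium enolate (LiHMDS, THF, −78 °C) with chloride 18 should give the 3-(2-methylenepent-4-enoyl) lactone F7. Ring-closing metathesis with the second-generation Hoveyda–Grubbs catalyst, now closing the seven-membered carbocycle by the same C3=C4 bond, comes back to the route at 22.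

**Further compounds**

F1 | step 9 | 5-(1-hydroxyprop-2-enyl)-2-methoxy-3-methyl-4-(3,4,5-trimethoxyphenyl)-2-vinylcyclopentan-1-one, ring configuration as in 19, carbinol epimers | C=C[C@@]1(OC)C(=O)[C@@H](C(O)C=C)[C@H](c2cc(OC)c(OC)c(OC)c2)[C@H]1C
F2 | step 9 | 2-hydroxy-5-methoxy-6-methyl-7-(3,4,5-trimethoxyphenyl)bicyclo[3.2.1]oct-3-en-8-one, ring configuration as in 20, carbinol epimers | OC1C=C[C@@]2(OC)C(=O)[C@@H]1[C@H](c3cc(OC)c(OC)c(OC)c3)[C@H]2C
F3 | step 9 | 5-methoxy-6-methyl-7-(3,4,5-trimethoxyphenyl)bicyclo[3.2.1]oct-3-ene-2,8-dione, configuration as in 20 | O=C1C=C[C@@]2(OC)C(=O)[C@@H]1[C@H](c3cc(OC)c(OC)c(OC)c3)[C@H]2C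
F4 | step 9 | 3-iodo-5-methoxy-6-methyl-7-(3,4,5-trimethoxyphenyl)bicyclo[3.2.1]oct-3-ene-2,8-dione, configuration as in 20 | O=C1C(I)=C[C@@]2(OC)C(=O)[C@@H]1[C@H](c3cc(OC)c(OC)c(OC)c3)[C@H]2C
F5 | step 5 | trimethyl{[(3R,4S)-3-methyl-4-(3,4,5-trimethoxyphenyl)-2-vinylcyclopent-1-en-1-yl]oxy}silane | C=CC1=C(O[Si](C)(C)C)C[C@H](c2cc(OC)c(OC)c(OC)c2)[C@H]1C
F6 | step 10 | (4S,5R,6R)-6-methoxy-5-methyl-4-(3,4,5-trimethoxyphenyl)-6-vinyltetrahydro-2H-pyran-2-one | C=C[C@@]1(OC)OC(=O)C[C@H](c2cc(OC)c(OC)c(OC)c2)[C@H]1C
F7 | step 10 | 6-methoxy-5-methyl-3-(2-methylenepent-4-enoyl)-4-(3,4,5-trimethoxyphenyl)-6-vinyltetrahydro-2H-pyran-2-one, configuration as in 22 | C=C[C@@]1(OC)OC(=O)[C@@H](C(=O)C(=C)CC=C)[C@H](c2cc(OC)c(OC)c(OC)c2)[C@H]1C
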